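The strategy closes the ten-membered carbocycle (C1–C10, germacrane numbering) last, across C7–C8, the bond between the lactone β-carbon and the acyloxy-bearing carbinol. The precursor is a seco-aldehyde that already holds the 3(2H)-furanone and the 4Z-olefin, with C8 as an aldehyde and the lactone disguised as a 3-(bromomethyl)butenolide. Divalent chromium turns the allylic bromide into an allylchromium reagent whose γ-carbon C7 adds to the aldehyde: one operation forms the C7–C8 bond, the carbocycle, both stereocentres and the exocyclic methylene of the α-methylene-γ-butyrolactone. The step exploits the 1,2-relationship between the C8 oxygen and the allylic C7 of the lactone ring. Mitsunobu esterification then inverts C8.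

Key step: step 11

Remark: locants follow germacrane numbering of the target (C1 ketone, C3 and C10 on the furanone oxygen, C4=C5, C6 lactone carbinol, C8 ester carbinol, C9 free carbinol, C11–C13 methylene lactone); starting materials 1 and 5 are taken as purchasable, and divinylzinc is used as a separately prepared salt-free solution (from vinylmagnesium bromide and ZnCl2).

Step 1
Reactants: 1 (Z)-3-methylpent-2-en-4-yn-1-ol
Product: 2 (Z)-3-methylpent-2-en-4-ynal
Conditions: activated MnO2 (15 equiv), CH2Cl2, 0 °C to rt, dark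
Reagents that add atoms: none
Why: Allylic oxidation with MnO2 is selective for the primary allylic alcohol, leaves the terminal alkyne alone and, run cold and in the dark, should keep the Z geometry that later becomes the C4=C5 olefin.

Step 2
Reactants: 2 (Z)-3-methylpent-2-en-4-ynal
Product: 3 (3S,4Z)-5-methylhepta-1,4-dien-6-yn-3-ol
Conditions: divinylzinc (1.5 equiv), (−)-MIB (10 mol %), toluene, −30 °C; aqueous work-up
Reagents that add atoms: divinylzinc, C=C[Zn]C=C
Why: Amino-alcohol-catalysed enantioselective organozinc addition to an aldehyde, in which (−)-MIB, as with dialkylzincs, should deliver the vinyl group to the Si face and so set the S carbinol (C6 of the target), the 1,2-addition at −30 °C being expected to outrun metalation of the terminal alkyne.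

Step 3
Reactants: 3 (3S,4Z)-5-methylhepta-1,4-dien-6-yn-3-ol
Product: 4 (3S,4Z)-5-methyl-3-(triethylsilyloxy)hepta-1,4-dien-6-yne
Conditions: TESCl, imidazole, CH2Cl2, 0 °C
Reagents that add atoms: chlorotriethylsilane, CC[Si](Cl)(CC)CC
Why: Standard silylation of a secondary alcohol; the TES ether masks the C6 hydroxyl, which as a Z-enynol would otherwise close onto the alkyne (5-exo-dig, furan formation) in step 6, and it can later be removed beside a TBS ether.

Step 4
Reactants: 5 2-C-methyl-D-erythrono-1,4-lactone, (3R,4R)-3,4-dihydroxy-3-methyloxolan-2-one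
Product: 6 (3R,4R)-4-(tert-butyldimethylsilyloxy)-3-hydroxy-3-methyloxolan-2-one
Conditions: TBSCl (1.2 equiv), imidazole, DMF, rt
Reagents that add atoms: tert-butyldimethylsilyl chloride, CC(C)(C)[Si](C)(C)Cl
Why: Chemoselective silylation of the secondary hydroxyl (C9 of the target) beside the hindered tertiary α-hydroxyl, which stays free for the furanone; both stereocentres (C9 and C10) come from the chiral pool.

Step 5
Reactants: 4 (3S,4Z)-5-methyl-3-(triethylsilyloxy)hepta-1,4-dien-6-yne; 6 (3R,4R)-4-(tert-butyldimethylsilyloxy)-3-hydroxy-3-methyloxolan-2-one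
Product: 9 (3R,4R)-4-(tert-butyldimethylsilyloxy)-3-methyl-2-[(3Z,5S)-3-methyl-5-(triethylsilyloxy)hepta-3,6-dien-1-yn-1-yl]oxolane-2,3-diol (alkynyl lactol, both anomers), via lithium acetylide 7 (not isolated), via lithium alkoxide 8 (not isolated)
Conditions: 4 with nBuLi (1.0 equiv), THF, −78 °C; 6 with LiHMDS (1.0 equiv), THF, −78 °C; combine, −78 to −40 °C; AcOH quench at −78 °C
Reagents that add atoms: none
Why: Addition of a lithium acetylide to a γ-lactone stops at the tetrahedral lithium hemiketalate at low temperature and gives the alkynyl lactol (a masked α'-hydroxy ynone) on quench, which forms the C1–C2 bond; the tertiary hydroxyl is carried as its lithium alkoxide so that it does not protonate the acetylide.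

Step 6
Reactants: 9 alkynyl lactol
Product: 11 (2R)-2-[(1R)-1-(tert-butyldimethylsilyloxy)-2-hydroxyethyl]-2-methyl-5-[(2Z,4S)-4-(triethylsilyloxy)hexa-2,5-dien-2-yl]furan-3(2H)-one, via β-diethylamino enone 10 (not isolated)
Conditions: Et2NH (2 equiv), EtOH, rt; then AcOH, rt
Reagents that add atoms: none
Why: Amine-mediated cyclisation of an α'-hydroxy ynone to a 3(2H)-furanone: diethylamine adds to the open-chain ynone tautomer, and on mild acidification the tertiary C10 hydroxyl displaces the amine at C3 by addition–elimination, which forms the C3–O bond and leaves the C8 primary alcohol free without touching a stereocentre or the isolated olefins.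

Step 7
Reactants: 11 furanone primary alcohol
Product: 12 (2S)-2-(tert-butyldimethylsilyloxy)-2-{(2R)-2-methyl-3-oxo-5-[(2Z,4S)-4-(triethylsilyloxy)hexa-2,5-dien-2-yl]-2,3-dihydrofuran-2-yl}acetaldehyde
Conditions: Dess–Martin periodinane, CH2Cl2, 0 °C to rt
Reagents that add atoms: none
Why: Dess–Martin oxidation converts the only free hydroxyl into the C8 aldehyde under near-neutral conditions that spare both silyl ethers and avoid base-induced β-elimination of the furanone oxygen from C10.

Step 8
Reactants: 12 TES-protected aldehyde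
Product: 13 (2S)-2-(tert-butyldimethylsilyloxy)-2-{(2R)-5-[(2Z,4S)-4-hydroxyhexa-2,5-dien-2-yl]-2-methyl-3-oxo-2,3-dihydrofuran-2-yl}acetaldehyde
Conditions: AcOH/THF/H2O (3:1:1), rt
Reagents that add atoms: none
Why: Selective acidic solvolysis of silyl ethers: the secondary TES ether should cleave far faster than the hindered TBS ether next to the quaternary centre, which frees the C6 hydroxyl.

Step 9
Reactants: 13 hydroxy aldehyde; 14 2-(bromomethyl)acrylic acid
Product: 15 (3S,4Z)-5-{(5R)-5-[(1S)-1-(tert-butyldimethylsilyloxy)-2-oxoethyl]-5-methyl-4-oxo-4,5-dihydrofuran-2-yl}hexa-1,4-dien-3-yl 2-(bromomethyl)acrylate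
Conditions: DIC, DMAP (5 mol %), CH2Cl2, −20 to 0 °C
Reagents that add atoms: none
Why: Steglich (carbodiimide) esterification of the only hydroxyl with retention at C6, low temperature and little DMAP being chosen to limit SN2' attack on the allylic bromide and base-induced elimination next to the aldehyde.

Step 10
Reactants: 15 bromomethylacrylate ester
Product: 16 (2S)-2-{(2R)-5-[(1Z)-1-[(2R)-4-(bromomethyl)-5-oxo-2,5-dihydrofuran-2-yl]prop-1-en-2-yl]-2-methyl-3-oxo-2,3-dihydrofuran-2-yl}-2-(tert-butyldimethylsilyloxy)acetaldehyde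
Conditions: second-generation Grubbs catalyst (H2IMes)(PCy3)Cl2Ru=CHPh (5 mol %), CH2Cl2 (5 mM), 40 °C
Reagents that add atoms: none
Why: Ring-closing metathesis between the terminal vinyl group and the 1,1-disubstituted acrylate closes the butenolide (C7=C11) with loss of ethylene, the trisubstituted conjugated C4=C5 and furanone olefins being inert and the ruthenium carbene tolerating the aldehyde and the allylic bromide.

Step 11
Reactants: 16 bromomethylbutenolide aldehyde
Product: 18 (6R,7R,8R,9R,10R)-9α-(tert-butyldimethylsilyloxy)-3,10-epoxy-8α-hydroxy-1-oxogermacra-2,4Z,11(13)-trien-12,6α-olide (8-epi-8-O-deacyl-9-O-TBS-lobatin B), via allylchromium dichloride 17 (not isolated)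
Conditions: CrCl2 (10 equiv), THF, rt, syringe-pump addition of 16 (final 1 mM); aqueous work-up
Reagents that add atoms: none
Why: Divalent chromium reduces the allylic C13–Br bond in two one-electron steps to the trivalent allylchromium 17, which adds to the C8 aldehyde through its γ-carbon C7 in a chair-like six-membered (Zimmerman–Traxler) transition state with shift of the double bond to C11=C13, an intramolecular Nozaki–Hiyama allylation of the kind established for 2-(bromomethyl)acrylates and 3-(bromomethyl)butenolides. The closure is exo-trig at the aldehyde: it forms the ten-membered carbocycle C1–C10, which by the shortest path through the furanone oxygen is a 9-exo-trig closure of the ring C7–C8–C9–C10–O–C3–C4–C5–C6. C7 is set by C6, because the tether carried on C5 should reach the butenolide face anti to the C5 substituent and give the trans-fused lactone (H-7α), the fusion this bridged ring accommodates with least strain. C8 is set by the chair, in which the ring-locked allyl geometry places C6 pseudo-equatorial on C7 and the aldehyde substituent C9 pseudo-equatorial, so that the new hydroxyl is 7,8-anti (8α), and the Felkin–Anh preference of the α-silyloxy aldehyde (8,9-anti) points the same way. The step needs γ- over α-attack, which is inherent in the SE2' pathway of allylchromium reagents, and ring closure over oligomerisation, which slow addition at millimolar concentration and the rigid furanone and Z-olefin holding the termini close should secure. The 8α-carbinol is the epimer that step 12 inverts.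

Step 12
Reactants: 18 8α-alcohol; 19 3-methylbutanoic (isovaleric) acid
Product: 20 (6R,7S,8S,9R,10R)-9α-(tert-butyldimethylsilyloxy)-3,10-epoxy-8β-(3-methylbutanoyloxy)-1-oxogermacra-2,4Z,11(13)-trien-12,6α-olide (9-O-TBS-lobatin B)
Conditions: PPh3, DIAD, toluene, 0 °C to rt
Reagents that add atoms: none
Why: Mitsunobu esterification, in which the 8α-hydroxyl is activated as its alkoxyphosphonium ion and displaced by isovalerate with SN2 inversion, so that the ester and the 8β (S) configuration of the target are installed in one operation.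

Step 13
Reactants: 20 9-O-TBS-lobatin B
Product: 21 lobatin B, (6R,7S,8S,9R,10R)-3,10-epoxy-9α-hydroxy-8β-(3-methylbutanoyloxy)-1-oxogermacra-2,4Z,11(13)-trien-12,6α-olide
Conditions: HF·pyridine, THF, 0 °C to rt
Reagents that add atoms: none
Why: Fluoride-mediated desilylation under acidic conditions removes the last TBS ether while avoiding the base-promoted 8→9 acyl migration and sparing the α-methylene lactone and the dienone.

Compound list
1 | (Z)-3-methylpent-2-en-4-yn-1-ol | OC/C=C(/C)C#C | starting material
2 | (Z)-3-methylpent-2-en-4-ynal | O=C/C=C(/C)C#C | intermediate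
3 | (3S,4Z)-5-methylhepta-1,4-dien-6-yn-3-ol | C=C[C@H](O)/C=C(/C)C#C | intermediate
4 | (3S,4Z)-5-methyl-3-(triethylsilyloxy)hepta-1,4-dien-6-yne | C=C[C@H](O[Si](CC)(CC)CC)/C=C(/C)C#C | intermediate
5 | 2-C-methyl-D-erythrono-1,4-lactone, (3R,4R)-3,4-dihydroxy-3-methyloxolan-2-one | O=C1[C@](C)(O)[C@H](O)CO1 | starting material
6 | (3R,4R)-4-(tert-butyldimethylsilyloxy)-3-hydroxy-3-methyloxolan-2-one | O=C1[C@](C)(O)[C@H](O[Si](C)(C)C(C)(C)C)CO1 | intermediate
7 | lithium acetylide of 4, [(3Z,5S)-3-methyl-5-(triethylsilyloxy)hepta-3,6-dien-1-yn-1-yl]lithium | [Li]C#C/C(C)=C\[C@H](C=C)O[Si](CC)(CC)CC | intermediate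
8 | lithium 3-alkoxide of lactone 6 | O=C1[C@](C)(O[Li])[C@H](O[Si](C)(C)C(C)(C)C)CO1 | intermediate
9 | (3R,4R)-4-(tert-butyldimethylsilyloxy)-3-methyl-2-[(3Z,5S)-3-methyl-5-(triethylsilyloxy)hepta-3,6-dien-1-yn-1-yl]oxolane-2,3-diol (both anomers) | OC1(C#C/C(C)=C\[C@H](C=C)O[Si](CC)(CC)CC)[C@](C)(O)[C@H](O[Si](C)(C)C(C)(C)C)CO1 | intermediate
10 | (3S,4Z,9R,10R)-10-(tert-butyldimethylsilyloxy)-6-(diethylamino)-9,11-dihydroxy-5,9-dimethyl-3-(triethylsilyloxy)undeca-1,4,6-trien-8-one (C6=C7 geometry undefined) | CCN(CC)C(=CC(=O)[C@](C)(O)[C@H](O[Si](C)(C)C(C)(C)C)CO)/C(C)=C\[C@H](C=C)O[Si](CC)(CC)CC | intermediate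
11 | (2R)-2-[(1R)-1-(tert-butyldimethylsilyloxy)-2-hydroxyethyl]-2-methyl-5-[(2Z,4S)-4-(triethylsilyloxy)hexa-2,5-dien-2-yl]furan-3(2H)-one | C=C[C@H](O[Si](CC)(CC)CC)/C=C(/C)C1=CC(=O)[C@](C)(O1)[C@H](O[Si](C)(C)C(C)(C)C)CO | intermediate
12 | (2S)-2-(tert-butyldimethylsilyloxy)-2-{(2R)-2-methyl-3-oxo-5-[(2Z,4S)-4-(triethylsilyloxy)hexa-2,5-dien-2-yl]-2,3-dihydrofuran-2-yl}acetaldehyde | C=C[C@H](O[Si](CC)(CC)CC)/C=C(/C)C1=CC(=O)[C@](C)(O1)[C@H](O[Si](C)(C)C(C)(C)C)C=O | intermediate
13 | (2S)-2-(tert-butyldimethylsilyloxy)-2-{(2R)-5-[(2Z,4S)-4-hydroxyhexa-2,5-dien-2-yl]-2-methyl-3-oxo-2,3-dihydrofuran-2-yl}acetaldehyde | C=C[C@H](O)/C=C(/C)C1=CC(=O)[C@](C)(O1)[C@H](O[Si](C)(C)C(C)(C)C)C=O | intermediate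
14 | 2-(bromomethyl)acrylic acid | C=C(CBr)C(=O)O | starting material
15 | (3S,4Z)-5-{(5R)-5-[(1S)-1-(tert-butyldimethylsilyloxy)-2-oxoethyl]-5-methyl-4-oxo-4,5-dihydrofuran-2-yl}hexa-1,4-dien-3-yl 2-(bromomethyl)acrylate | C=C[C@H](OC(=O)C(=C)CBr)/C=C(/C)C1=CC(=O)[C@](C)(O1)[C@H](O[Si](C)(C)C(C)(C)C)C=O | intermediate
16 | (2S)-2-{(2R)-5-[(1Z)-1-[(2R)-4-(bromomethyl)-5-oxo-2,5-dihydrofuran-2-yl]prop-1-en-2-yl]-2-methyl-3-oxo-2,3-dihydrofuran-2-yl}-2-(tert-butyldimethylsilyloxy)acetaldehyde | BrCC1=C[C@H](OC1=O)/C=C(/C)C2=CC(=O)[C@](C)(O2)[C@H](O[Si](C)(C)C(C)(C)C)C=O | intermediate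
17 | allylchromium dichloride from 16 (CrCl2 in place of Br on the butenolide CH2, trivalent chromium) | Cl[Cr](Cl)CC1=C[C@H](OC1=O)/C=C(/C)C2=CC(=O)[C@](C)(O2)[C@H](O[Si](C)(C)C(C)(C)C)C=O | intermediate
18 | (6R,7R,8R,9R,10R)-9α-(tert-butyldimethylsilyloxy)-3,10-epoxy-8α-hydroxy-1-oxogermacra-2,4Z,11(13)-trien-12,6α-olide | C=C1C(=O)O[C@@H]2/C=C(/C)C3=CC(=O)[C@](C)(O3)[C@H](O[Si](C)(C)C(C)(C)C)[C@H](O)[C@@H]12 | intermediate
19 | 3-methylbutanoic acid (isovaleric acid) | CC(C)CC(=O)O | starting material
20 | (6R,7S,8S,9R,10R)-9α-(tert-butyldimethylsilyloxy)-3,10-epoxy-8β-(3-methylbutanoyloxy)-1-oxogermacra-2,4Z,11(13)-trien-12,6α-olide | C=C1C(=O)O[C@@H]2/C=C(/C)C3=CC(=O)[C@](C)(O3)[C@H](O[Si](C)(C)C(C)(C)C)[C@@H](OC(=O)CC(C)C)[C@@H]12 | intermediate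
21 | lobatin B | C=C1C(=O)O[C@@H]2/C=C(/C)C3=CC(=O)[C@](C)(O3)[C@H](O)[C@@H](OC(=O)CC(C)C)[C@@H]12 | target

Total step count: 13. Longest linear sequence: 12 steps (steps 1–3 and 5–13, from 1); the branch from 5 joins at step 5.

Steps most likely to fail

Step 11 (macrocyclisation). The allylchromium species may add intermolecularly (oligomerisation), be protonated before it closes the ring, or add through the wrong butenolide face. The fallback sets out from 16 and changes the allyl metal to boron. Zerovalent-palladium-catalysed borylation (Pd2(dba)3, B2pin2, DMSO/toluene, rt) should give the isolable 2-(alkoxycarbonyl)allylboronate, (2S)-2-(tert-butyldimethylsilyloxy)-2-{(2R)-2-methyl-3-oxo-5-[(1Z)-1-[(2R)-5-oxo-4-(pinacolborylmethyl)-2,5-dihydrofuran-2-yl]prop-1-en-2-yl]-2,3-dihydrofuran-2-yl}acetaldehyde F1. In dilute toluene with catalytic Sc(OTf)3 or on heating, F1 should undergo intramolecular allylboration through a closed chair to the pinacol borate ester of the macrocyclic alcohol F2, which hydrolyses on work-up. The fallback comes back to the route at 18.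

Step 12 (Mitsunobu inversion). Activation of the hindered C8 carbinol may be slow, and E2 elimination toward C7 or phosphine addition to the methylene lactone may compete with substitution. The fallback sets out from 18 and separates activation from displacement. Chloromethanesulfonyl chloride and pyridine (CH2Cl2, 0 °C) give the 8α-chloromethanesulfonate F3, and cesium isovalerate with 18-crown-6 in toluene displaces it with inversion. The fallback comes back at 20.

Step 2 (asymmetric vinylation). Enantioselectivity may erode, or the organozinc may metalate the terminal alkyne and open alkynylation pathways. The fallback sets out from 2 and replaces asymmetric catalysis by resolution. Vinylmagnesium bromide (THF, −78 °C) gives racemic (Z)-5-methylhepta-1,4-dien-6-yn-3-ol F4. Candida antarctica lipase B with vinyl acetate in hexane should, following the Kazlauskas rule, acetylate the R enantiomer to (3R,4Z)-5-methylhepta-1,4-dien-6-yn-3-yl acetate F5 and leave the S alcohol. The fallback comes back at 3.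

Further compounds
F1 | step 11 | (2S)-2-(tert-butyldimethylsilyloxy)-2-{(2R)-2-methyl-3-oxo-5-[(1Z)-1-[(2R)-5-oxo-4-[(4,4,5,5-tetramethyl-1,3,2-dioxaborolan-2-yl)methyl]-2,5-dihydrofuran-2-yl]prop-1-en-2-yl]-2,3-dihydrofuran-2-yl}acetaldehyde | CC1(C)OB(CC2=C[C@H](OC2=O)/C=C(/C)C3=CC(=O)[C@](C)(O3)[C@H](O[Si](C)(C)C(C)(C)C)C=O)OC1(C)C
F2 | step 11 | 8-O-(4,4,5,5-tetramethyl-1,3,2-dioxaborolan-2-yl) derivative of 18 | C=C1C(=O)O[C@@H]2/C=C(/C)C3=CC(=O)[C@](C)(O3)[C@H](O[Si](C)(C)C(C)(C)C)[C@H](OB4OC(C)(C)C(C)(C)O4)[C@@H]12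
F3 | step 12 | 8α-chloromethanesulfonate of 18 | C=C1C(=O)O[C@@H]2/C=C(/C)C3=CC(=O)[C@](C)(O3)[C@H](O[Si](C)(C)C(C)(C)C)[C@H](OS(=O)(=O)CCl)[C@@H]12
F4 | step 2 | racemic (Z)-5-methylhepta-1,4-dien-6-yn-3-ol | C=CC(O)/C=C(/C)C#C
F5 | step 2 | (3R,4Z)-5-methylhepta-1,4-dien-6-yn-3-yl acetate | C=C[C@@H](OC(C)=O)/C=C(/C)C#C
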